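Where two steps consume the same pair of reactants by the same rate law, at fixed temperature, the ratio of their rates stays constant however the concentrations wander. Substrate and reagent form target and side product in just this way, here in flasks that differ in their charge of substrate.

all flasks: gas 4.7 mM (held); time 8.0 min

|  | substrate |
|---|---|
| dawn | 0.050 M |
| winter | 0.15 M |
| spring | 0.50 M |

    reagent → decomposition product (k1 = 7.6 × 10⁻⁷ s⁻¹)
    substrate + reagent → side product (k2 = 1.0 M⁻¹ s⁻¹)
    gas ⇌ reagent, rate k3*(csat - [reagent]) (k3 = 0.21 s⁻¹, csat = 4.7 mM)
    intermediate A ⇌ intermediate C (K4 = 0.58, k4 = 0.0019 s⁻¹)
    substrate + reagent → target (k5 = 16 M⁻¹ s⁻¹)
    intermediate A ⇌ intermediate B (K6 = 0.90, k6 = 0.0072 s⁻¹)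
    substrate ⇌ intermediate A (K7 = 0.35, k7 = 1.7 × 10⁻⁴ s⁻¹)

- at the start none of reagent is dissolved
- "hardly changes" means that all values lie within two and a half points (for a concentration: within two and a half percent of the largest)
- run time (dawn): 8.0 min

- share of target in all that became target or side product for dawn, winter, spring, in this order
- the shape of the row from first to last (hardly changes / rises, then falls / rises all the way / falls, then rises / falls all the way)

Before I take any number, I ask what an error in each given value does to the share. The transfer coefficient, the saturation concentration, the decomposition constant, the constants of the intermediates and the charge of substrate act on c(substrate) or c(reagent). These two stand as the same product in both rates: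

rate to target / rate to side product = (target constant · c(substrate) · c(reagent)) / (side constant · c(substrate) · c(reagent)) = target constant / side constant

So those values cancel from the quotient. They change how much forms and how soon, but not the division. The two rate constants stay in it, and an error there shows: with twice the side constant, the share reads 88.9%. These are the two numbers I need to know well.

Their ratio, the selectivity factor, is 16.0, with the target constant larger than the side constant. The quotient holds from the first moment, so the amounts formed keep it too. I carry the split, the target constant divided by the sum of the target and side constants:

split = 16 M⁻¹ s⁻¹ / (16 M⁻¹ s⁻¹ + 1.0 M⁻¹ s⁻¹) = 94.1%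

My row is therefore flat at that value. The forecast gives 94.1%, 94.1% and 94.1%, shape hardly changes, and says the other processes “change how much product forms but not this split”. That is the same cancellation as mine.

The simulation gives 94.1%, 94.1% and 94.1%, shape hardly changes. Spring ends with 7.7% of its substrate left, against 0% in dawn. Put to use on spring, the split of 94.1%, which is 16.0 parts of target to one of side product, pairs side product of 5.20% of the substrate charged with target of 83.2%, and spring holds 83.2%. On winter, side product of 5.80% goes by the same split with target of 92.8%, and winter holds 92.8% of target.

The constants come from no measurement; the result is computed.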